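**Retrosynthetic overview**
1. The strategy rests on the trans-vicinal pair C8–O / C7–isopropyl on the seven-membered ring (C1, C5–C10), which is a homoallylic alcohol once isopropyl is read as isopropenyl. The target is therefore traced back (isopropenyl hydrogenation, C8 angeloylation, desilylation, C6 inversion with acetate) to a 6-epi-7-isopropenylguai-1(10)-en-8-ol bis-silyl ether.
2. Seven-membered ring, formed last: the C7–C8 bond by Lewis acid carbonyl-ene closure of a (Z)-cyclopentylidene aldehyde that carries a 6S silyloxy 2-methylpropenyl arm on C5.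
3. C6–C7 bond: Felkin–Anh addition of 2-methylpropenylmagnesium bromide to a C6 aldehyde. C6 and C8 are the two ends of a cis-diol cleaved by periodate and told apart as C6 aldehyde and C8 pivalate.
4. Temporary six-membered ring, formed second and opened again: Diels–Alder addition of vinylene carbonate to a 1-isopropenylcyclopentene, which fixes the (Z)-C1=C10 geometry and sets C5.
5. Five-membered ring, formed first: enyne ring-closing metathesis of an oct-1-en-6-yne made from (S)-linalool, which supplies C4.

Key step: step 15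

Remark: guaiane numbering is used for all intermediates (five-membered ring C1–C5; seven-membered ring C1, C5–C10; C11–C13 isopropyl; C14 on C10; C15 on C4).
Assumption: (S)-(+)-linalool is taken as commercially available in high enantiomeric purity; it is the only source of absolute configuration.
Remark: the Diels–Alder adduct is drawn as the endo isomer; an exo isomer would converge, because both carbinol carbons become CH2OH after ring opening.

**Route**

Step 1
Reactants: 1 (S)-linalool
Product: 2 (3S)-3,7-dimethyl-3-(triethylsilyloxy)octa-1,6-diene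
Conditions: TESOTf, 2,6-lutidine, CH2Cl2, −78 → 0 °C
Reagents that add atoms: triethylsilyl trifluoromethanesulfonate, CC[Si](CC)(CC)OS(=O)(=O)C(F)(F)F
Why: Silyl triflate silylation of the tertiary allylic alcohol; C4 is carried over unchanged from 1, and the bulky OSiEt3 group later shields one face of C5.

Step 2
Reactants: 2 (3S)-3,7-dimethyl-3-(triethylsilyloxy)octa-1,6-diene
Product: 3 (4S)-4-methyl-4-(triethylsilyloxy)hex-5-enal
Conditions: O3 (1.0 equiv), CH2Cl2, −78 °C; Me2S, −78 °C → rt
Reagents that add atoms: ozone, [O-][O+]=O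
Why: Chemoselective ozonolysis with reductive work-up; the electron-rich trisubstituted alkene reacts much faster than the hindered monosubstituted vinyl group.

Step 3
Reactants: 3 (4S)-4-methyl-4-(triethylsilyloxy)hex-5-enal
Product: 4 (3S)-7,7-dibromo-3-methyl-3-(triethylsilyloxy)hepta-1,6-diene
Conditions: CBr4, PPh3, Zn, CH2Cl2, rt; then 3, 0 °C → rt
Reagents that add atoms: carbon tetrabromide, BrC(Br)(Br)Br
Why: Corey–Fuchs dibromo-olefination with the zinc-generated ylide is neutral, so the silyl ether and the vinyl group are untouched; the new carbon becomes C10.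

Step 4
Reactants: 4 (3S)-7,7-dibromo-3-methyl-3-(triethylsilyloxy)hepta-1,6-diene
Product: 6 (3S)-3-methyl-3-(triethylsilyloxy)oct-1-en-6-yne, via lithium acetylide 5 (not isolated)
Conditions: n-BuLi (2.1 equiv), THF, −78 °C; then MeI, −78 °C → rt
Reagents that add atoms: iodomethane, CI
Why: Second stage of the Corey–Fuchs alkyne synthesis (bromine–lithium exchange, α-elimination, 1,2-hydrogen shift), with the lithium acetylide methylated in the flask; the methyl group becomes C14.

Step 5
Reactants: 6 (3S)-3-methyl-3-(triethylsilyloxy)oct-1-en-6-yne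
Product: 7 (S)-triethyl{[1-methyl-3-(prop-1-en-2-yl)cyclopent-2-en-1-yl]oxy}silane
Conditions: second-generation Grubbs catalyst RuCl2(=CHPh)(PCy3)(H2IMes) (5 mol %), ethylene (1 atm), CH2Cl2, 40 °C
Reagents that add atoms: none
Why: Ring-closing enyne metathesis of the 1,6-enyne in the exo mode closes the five-membered ring and leaves the 2-propenyl group on C1 as a 1,3-diene; ethylene keeps the ruthenium methylidene alive, so the cycle can start at the alkyne and need not initiate at the hindered vinyl group.

Step 6
Reactants: 7 (S)-triethyl{[1-methyl-3-(prop-1-en-2-yl)cyclopent-2-en-1-yl]oxy}silane; 8 vinylene carbonate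
Product: 9 endo cyclic carbonate adduct (4S,5R,6R,8S; hydrindene with C1=C10 in the six-membered ring; H5 cis to OSiEt3; carbonate oxygens on C6 and C8 cis to the C4 methyl)
Conditions: 8 (4 equiv), BHT (cat.), toluene, sealed tube, 170 °C
Reagents that add atoms: none
Why: Thermal Diels–Alder reaction of the s-cis semicyclic diene with the cis-enediol equivalent; the new C1=C10 double bond lies inside the six-membered ring, which fixes C9 and C5 cis on it, and the dienophile should add to the face of C5 away from the OSiEt3 group (syn to the C4 methyl), which sets C5 with H5 cis to the silyloxy group.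

Step 7
Reactants: 9 endo cyclic carbonate adduct
Product: 10 (4S,5R,6R,8S) cis-6,8-diol of the hydrindene
Conditions: K2CO3, MeOH, rt
Reagents that add atoms: none
Why: Base-catalysed methanolysis (transesterification) of the cyclic carbonate frees the cis-diol without touching the tertiary silyl ether.

Step 8
Reactants: 10 (4S,5R,6R,8S) cis-6,8-diol of the hydrindene
Product: 12 (3Z)-3-[(2R,3S)-2-(hydroxymethyl)-3-methyl-3-(triethylsilyloxy)cyclopentylidene]butan-1-ol, via dialdehyde 11 (not isolated)
Conditions: NaIO4 on SiO2, CH2Cl2, 0 °C; filter; NaBH4, MeOH, 0 °C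
Reagents that add atoms: none
Why: Periodate glycol cleavage opens the six-membered ring with the (Z)-tetrasubstituted alkene intact, and immediate borohydride reduction prevents enolisation of the doubly β,γ-unsaturated dialdehyde at C5.

Step 9
Reactants: 12 (3Z)-3-[(2R,3S)-2-(hydroxymethyl)-3-methyl-3-(triethylsilyloxy)cyclopentylidene]butan-1-ol
Product: 13 (3Z)-3-[(2R,3S)-2-(hydroxymethyl)-3-methyl-3-(triethylsilyloxy)cyclopentylidene]butyl pivalate
Conditions: PivCl (1.05 equiv), pyridine, CH2Cl2, −20 °C
Reagents that add atoms: pivaloyl chloride, CC(C)(C)C(=O)Cl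
Why: Sterically controlled acylation: the unhindered C8 primary alcohol should react much faster than the C6 primary alcohol, which sits on a ring carbon flanked by the quaternary C4 and the tetrasubstituted alkene.

Step 10
Reactants: 13 (3Z)-3-[(2R,3S)-2-(hydroxymethyl)-3-methyl-3-(triethylsilyloxy)cyclopentylidene]butyl pivalate
Product: 14 (3Z)-3-[(2S,3S)-2-formyl-3-methyl-3-(triethylsilyloxy)cyclopentylidene]butyl pivalate
Conditions: Dess–Martin periodinane, NaHCO3, CH2Cl2, 0 °C
Reagents that add atoms: none
Why: Buffered Dess–Martin oxidation is neutral and non-enolising, so the α-stereocentre C5 of the β,γ-unsaturated aldehyde is not epimerised and the alkene stays in place.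

Step 11
Reactants: 14 (3Z)-3-[(2S,3S)-2-formyl-3-methyl-3-(triethylsilyloxy)cyclopentylidene]butyl pivalate; 15 1-bromo-2-methylpropene
Product: 17 (3Z)-3-{(2R,3S)-2-[(1S)-1-hydroxy-3-methylbut-2-en-1-yl]-3-methyl-3-(triethylsilyloxy)cyclopentylidene}butyl pivalate, via Grignard reagent 16 (not isolated)
Conditions: 15, Mg, THF, 40 °C; then 14, THF, −78 °C; aq. NH4Cl
Reagents that add atoms: none
Why: Grignard addition under Felkin–Anh control, the nucleophile entering anti to the quaternary C4 and past H5, should set C6 as the 6S (6-epi) alcohol; the hindered pivalate is inert at −78 °C.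

Step 12
Reactants: 17 6S allylic alcohol
Product: 18 (3Z)-3-{(2R,3S)-2-[(1S)-1-(tert-butyldimethylsilyloxy)-3-methylbut-2-en-1-yl]-3-methyl-3-(triethylsilyloxy)cyclopentylidene}butyl pivalate
Conditions: TBSOTf, 2,6-lutidine, CH2Cl2, −78 → 0 °C
Reagents that add atoms: tert-butyldimethylsilyl trifluoromethanesulfonate, CC(C)(C)[Si](C)(C)OS(=O)(=O)C(F)(F)F
Why: Silyl triflate silylation of the hindered secondary allylic alcohol; the bulky silyloxy group is the control element of the ene step.

Step 13
Reactants: 18 bis-silyl ether pivalate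
Product: 19 (3Z)-3-{(2R,3S)-2-[(1S)-1-(tert-butyldimethylsilyloxy)-3-methylbut-2-en-1-yl]-3-methyl-3-(triethylsilyloxy)cyclopentylidene}butan-1-ol
Conditions: i-Bu2AlH, CH2Cl2, −78 °C; aq. potassium sodium tartrate
Reagents that add atoms: none
Why: Reductive cleavage of the pivalate by the aluminium hydride leaves both silyl ethers and both alkenes untouched.

Step 14
Reactants: 19 primary alcohol
Product: 20 (3Z)-3-{(2R,3S)-2-[(1S)-1-(tert-butyldimethylsilyloxy)-3-methylbut-2-en-1-yl]-3-methyl-3-(triethylsilyloxy)cyclopentylidene}butanal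
Conditions: Dess–Martin periodinane, NaHCO3, CH2Cl2, 0 °C; used at once
Reagents that add atoms: none
Why: Buffered Dess–Martin oxidation gives the β,γ-unsaturated aldehyde without migration of the C1=C10 double bond into conjugation.

Step 15
Reactants: 20 (Z)-cyclopentylidene aldehyde with the 6S silyloxy 2-methylpropenyl arm
Product: 21 (4S,5R,6S,7R,8S)-6-(tert-butyldimethylsilyloxy)-4-(triethylsilyloxy)guaia-1(10),11-dien-8-ol
Conditions: Me2AlCl (2 equiv), CH2Cl2, −78 → −40 °C
Reagents that add atoms: none
Why: Me2AlCl activates the aldehyde, and C7 of the 2-methylpropenyl group bonds to C8 while a hydrogen of the (E)-methyl group passes to the carbonyl oxygen through a six-membered array, so the double bond moves to C11=C12 (isopropenyl) and the aluminium alkoxide formed with loss of methane keeps the medium free of protic acid. The closest known reaction is the Lewis acid-promoted intramolecular carbonyl-ene reaction with the aldehyde tethered to the olefinic terminus of the ene unit (citronellal to isopulegol), here one ring size larger. The seven-membered ring (C1, C5–C10) closes in the 7-exo-trig mode at the aldehyde carbon with the reacting alkene left outside the ring, and the (Z)-C1=C10 double bond, which holds C5 and C9 cis, brings C7 and C8 together. C7 is controlled by C6: allylic 1,3-strain with the (Z)-methyl group keeps H6 in the alkene plane, the tether through C5 then covers one face and the silyloxy group the other, and with 6S this face gives 7R (silyloxy and isopropenyl trans). C8 is controlled by the ene geometry: the carbonyl oxygen points outward, anti to C6 and next to the (E)-methyl group, which places hydroxyl trans to isopropenyl (8S). The step needs C7 face selectivity, and this requires a boat-like arrangement of the forming cycloheptene, because the chair-like alternative would force the silyloxy group into the alkene plane against the (Z)-methyl group and lead to the 7,8-bis-epimer; the large SiMe2t-Bu group is chosen to raise that penalty.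

Step 16
Reactants: 21 ene product
Product: 22 (4S,5R,6S,7R,8S)-6-(tert-butyldimethylsilyloxy)-4-(triethylsilyloxy)guai-1(10)-en-8-ol
Conditions: H2 (1–4 atm), RhCl(PPh3)3 (10 mol %), benzene, rt
Reagents that add atoms: none
Why: Homogeneous hydrogenation with RhCl(PPh3)3 reduces the 1,1-disubstituted isopropenyl group and leaves the tetrasubstituted C1=C10 double bond untouched; no stereocentre is created.

Step 17
Reactants: 22 8-hydroxy bis-silyl ether; 23 angelic acid
Product: 25 (4S,5R,6S,7R,8S)-8-angeloyloxy-6-(tert-butyldimethylsilyloxy)-4-(triethylsilyloxy)guai-1(10)-ene, via mixed anhydride 24 (not isolated)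
Conditions: 23, 2,4,6-Cl3C6H2COCl, Et3N, toluene, rt; then 22, 80 °C
Reagents that add atoms: none
Why: Yamaguchi-type mixed anhydride esterification run without a nucleophilic catalyst acylates the hindered C8 alcohol with retention at C8 and should avoid (Z)→(E) isomerisation of the angeloyl group.

Step 18
Reactants: 25 angelate bis-silyl ether
Product: 26 (4S,5R,6S,7S,8S)-8-angeloyloxyguai-1(10)-ene-4,6-diol (6-epi diol; the C7 descriptor changes through priorities only)
Conditions: HF·pyridine, pyridine, THF, 0 °C → rt
Reagents that add atoms: none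
Why: Fluoride-mediated desilylation removes both silyl ethers under buffered, mildly acidic conditions that spare the angelate and disfavour acyl migration from O8 to O6.

Step 19
Reactants: 26 6-epi diol
Product: 27 (4S,5R,6R,7R,8S)-6-acetoxy-8-angeloyloxyguai-1(10)-en-4-ol (CNP0258590.1)
Conditions: PPh3, diisopropyl azodicarboxylate, AcOH, toluene, 0 °C → rt
Reagents that add atoms: acetic acid, CC(=O)O
Why: Mitsunobu esterification: the secondary C6 alcohol is activated as the oxyphosphonium ion and displaced by acetate with inversion (SN2), which turns 6S into the 6R acetate, while the tertiary C4 alcohol does not react.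

**Compound list**
1 | (S)-(+)-linalool | C=C[C@@](C)(O)CCC=C(C)C | starting material
2 | (3S)-3,7-dimethyl-3-(triethylsilyloxy)octa-1,6-diene | C=C[C@@](C)(O[Si](CC)(CC)CC)CCC=C(C)C | intermediate
3 | (4S)-4-methyl-4-(triethylsilyloxy)hex-5-enal | C=C[C@@](C)(O[Si](CC)(CC)CC)CCC=O | intermediate
4 | (3S)-7,7-dibromo-3-methyl-3-(triethylsilyloxy)hepta-1,6-diene | C=C[C@@](C)(O[Si](CC)(CC)CC)CCC=C(Br)Br | intermediate
5 | lithium acetylide of (3S)-3-methyl-3-(triethylsilyloxy)hept-1-en-6-yne | C=C[C@@](C)(O[Si](CC)(CC)CC)CCC#C[Li] | intermediate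
6 | (3S)-3-methyl-3-(triethylsilyloxy)oct-1-en-6-yne | C=C[C@@](C)(O[Si](CC)(CC)CC)CCC#CC | intermediate
7 | (S)-triethyl{[1-methyl-3-(prop-1-en-2-yl)cyclopent-2-en-1-yl]oxy}silane | CC(=C)C1=C[C@@](C)(O[Si](CC)(CC)CC)CC1 | intermediate
8 | vinylene carbonate | O=C1OC=CO1 | starting material
9 | endo Diels–Alder cyclic carbonate (4S,5R,6R,8S) | O=C1O[C@H]2CC(C)=C3CC[C@](C)(O[Si](CC)(CC)CC)[C@H]3[C@H]2O1 | intermediate
10 | cis-6,8-diol of the hydrindene (4S,5R,6R,8S) | O[C@H]1CC(C)=C2CC[C@](C)(O[Si](CC)(CC)CC)[C@H]2[C@H]1O | intermediate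
11 | (3Z)-3-[(2S,3S)-2-formyl-3-methyl-3-(triethylsilyloxy)cyclopentylidene]butanal | O=CC/C(C)=C1/CC[C@](C)(O[Si](CC)(CC)CC)[C@H]1C=O | intermediate
12 | (3Z)-3-[(2R,3S)-2-(hydroxymethyl)-3-methyl-3-(triethylsilyloxy)cyclopentylidene]butan-1-ol | OCC/C(C)=C1/CC[C@](C)(O[Si](CC)(CC)CC)[C@H]1CO | intermediate
13 | (3Z)-3-[(2R,3S)-2-(hydroxymethyl)-3-methyl-3-(triethylsilyloxy)cyclopentylidene]butyl pivalate | CC(C)(C)C(=O)OCC/C(C)=C1/CC[C@](C)(O[Si](CC)(CC)CC)[C@H]1CO | intermediate
14 | (3Z)-3-[(2S,3S)-2-formyl-3-methyl-3-(triethylsilyloxy)cyclopentylidene]butyl pivalate | CC(C)(C)C(=O)OCC/C(C)=C1/CC[C@](C)(O[Si](CC)(CC)CC)[C@H]1C=O | intermediate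
15 | 1-bromo-2-methylpropene | CC(C)=CBr | starting material
16 | 2-methylprop-1-enylmagnesium bromide | CC(C)=C[Mg]Br | intermediate
17 | (3Z)-3-{(2R,3S)-2-[(1S)-1-hydroxy-3-methylbut-2-en-1-yl]-3-methyl-3-(triethylsilyloxy)cyclopentylidene}butyl pivalate | CC(C)(C)C(=O)OCC/C(C)=C1/CC[C@](C)(O[Si](CC)(CC)CC)[C@H]1[C@@H](O)C=C(C)C | intermediate
18 | tert-butyldimethylsilyl ether of 17 | CC(C)(C)C(=O)OCC/C(C)=C1/CC[C@](C)(O[Si](CC)(CC)CC)[C@H]1[C@@H](O[Si](C)(C)C(C)(C)C)C=C(C)C | intermediate
19 | (3Z)-3-{(2R,3S)-2-[(1S)-1-(tert-butyldimethylsilyloxy)-3-methylbut-2-en-1-yl]-3-methyl-3-(triethylsilyloxy)cyclopentylidene}butan-1-ol | OCC/C(C)=C1/CC[C@](C)(O[Si](CC)(CC)CC)[C@H]1[C@@H](O[Si](C)(C)C(C)(C)C)C=C(C)C | intermediate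
20 | (3Z)-3-{(2R,3S)-2-[(1S)-1-(tert-butyldimethylsilyloxy)-3-methylbut-2-en-1-yl]-3-methyl-3-(triethylsilyloxy)cyclopentylidene}butanal | O=CC/C(C)=C1/CC[C@](C)(O[Si](CC)(CC)CC)[C@H]1[C@@H](O[Si](C)(C)C(C)(C)C)C=C(C)C | intermediate
21 | (4S,5R,6S,7R,8S)-6-(tert-butyldimethylsilyloxy)-4-(triethylsilyloxy)guaia-1(10),11-dien-8-ol | O[C@H]1CC(C)=C2CC[C@](C)(O[Si](CC)(CC)CC)[C@H]2[C@@H](O[Si](C)(C)C(C)(C)C)[C@@H]1C(C)=C | intermediate
22 | (4S,5R,6S,7R,8S)-6-(tert-butyldimethylsilyloxy)-4-(triethylsilyloxy)guai-1(10)-en-8-ol | O[C@H]1CC(C)=C2CC[C@](C)(O[Si](CC)(CC)CC)[C@H]2[C@@H](O[Si](C)(C)C(C)(C)C)[C@@H]1C(C)C | intermediate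
23 | angelic acid, (Z)-2-methylbut-2-enoic acid | C/C=C(/C)C(=O)O | starting material
24 | angelic 2,4,6-trichlorobenzoic anhydride | C/C=C(/C)C(=O)OC(=O)c1c(Cl)cc(Cl)cc1Cl | intermediate
25 | (4S,5R,6S,7R,8S)-8-angeloyloxy-6-(tert-butyldimethylsilyloxy)-4-(triethylsilyloxy)guai-1(10)-ene | C/C=C(/C)C(=O)O[C@H]1CC(C)=C2CC[C@](C)(O[Si](CC)(CC)CC)[C@H]2[C@@H](O[Si](C)(C)C(C)(C)C)[C@@H]1C(C)C | intermediate
26 | (4S,5R,6S,7S,8S)-8-angeloyloxyguai-1(10)-ene-4,6-diol | C/C=C(/C)C(=O)O[C@H]1CC(C)=C2CC[C@](C)(O)[C@H]2[C@@H](O)[C@@H]1C(C)C | intermediate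
27 | (4S,5R,6R,7R,8S)-6-acetoxy-8-angeloyloxyguai-1(10)-en-4-ol, CNP0258590.1 | C/C=C(/C)C(=O)O[C@H]1CC(C)=C2CC[C@](C)(O)[C@H]2[C@H](OC(C)=O)[C@@H]1C(C)C | target

**Count**
Total step count: 19. Longest linear sequence: 19 steps (1 → 27); 15 and 23 enter as commercial reagents.

**Steps most likely to fail**

Step 15 (key step). What may go wrong: closure through the chair-like tether arrangement, with the silyloxy group in the alkene plane, would deliver the wrong face of C7; the β,γ-unsaturated aldehyde may isomerise to the conjugated enal under the Lewis acid; the allylic silyl ether may ionise. The fallback replaces the ene reaction by an intramolecular Hosomi–Sakurai allylation; it sets out from aldehyde 14 and comes back to the route at 21. Zirconium-catalysed carboalumination of commercial 3-(trimethylsilyl)propyne (Me3Al, Cp2ZrCl2, then I2) should give (E)-1-iodo-2-methyl-3-(trimethylsilyl)prop-1-ene F1. Iodine–lithium exchange (t-BuLi, Et2O, −78 °C) gives the alkenyllithium F2, which is added to 14 under the same Felkin–Anh control to give the 6S alcohol F3. Silylation (TBSOTf, 2,6-lutidine) gives the bis-silyl ether F4, pivalate cleavage (i-Bu2AlH) the primary alcohol F5, and Dess–Martin oxidation the aldehyde F6. BF3·OEt2 in CH2Cl2 at −78 °C should then form the C7–C8 bond by attack of the allylsilane γ-carbon on the aldehyde with loss of the silyl group, which gives 21 directly. The open, stepwise transition state does not need the hydrogen-transfer geometry. The allylsilane is far more nucleophilic than the alkene, so the aldehyde has less time to isomerise. The Lewis acid can also be varied freely.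

Step 19. What may go wrong: slow formation of the oxyphosphonium ion at the congested C6 hydroxyl, and E2 loss of the allylic H5 to a conjugated diene instead of substitution. The fallback separates activation from displacement; it sets out from 26 and comes back at 27. Chloromethanesulfonyl chloride and pyridine in CH2Cl2 at 0 °C convert the secondary alcohol into the chloromethanesulfonate F7 (the tertiary C4 alcohol should not react). CsOAc with 18-crown-6 in toluene then displaces the sulfonate with inversion to give 27. A small, very reactive sulfonate and a weakly basic, unsolvated acetate are the known remedy for hindered secondary alcohols that resist the redox condensation.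

Step 6. What may go wrong: sluggish cycloaddition at the hindered terminus C5 at 170 °C, with thermal loss of the tertiary allylic silyl ether or diene dimerisation, and eroded facial selectivity at that temperature. The fallback uses a far more reactive acetylene equivalent followed by dihydroxylation; it sets out from 7 and comes back at 10 or 12. (E)-1,2-Bis(phenylsulfonyl)ethene (commercial) should add in toluene at 80–110 °C to give the disulfone F8. Na(Hg) in phosphate-buffered methanol removes both sulfonyl groups to give the cyclohexa-1,4-diene F9. OsO4 (cat.) with N-methylmorpholine N-oxide should dihydroxylate the cis-disubstituted C6=C8 double bond in preference to the tetrasubstituted C1=C10 double bond. This gives 10 and/or its 6,8-bis-epimer F10; both give 12 under the conditions of step 8.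

Further compounds
F1 | step 15 | (E)-1-iodo-2-methyl-3-(trimethylsilyl)prop-1-ene | C[Si](C)(C)C/C(C)=C/I
F2 | step 15 | (E)-2-methyl-3-(trimethylsilyl)prop-1-enyllithium | C[Si](C)(C)C/C(C)=C/[Li]
F3 | step 15 | 6S alcohol with (E)-allylsilane arm, C8 pivalate | CC(C)(C)C(=O)OCC/C(C)=C1/CC[C@](C)(O[Si](CC)(CC)CC)[C@H]1[C@@H](O)/C=C(\C)C[Si](C)(C)C
F4 | step 15 | tert-butyldimethylsilyl ether of F3 | CC(C)(C)C(=O)OCC/C(C)=C1/CC[C@](C)(O[Si](CC)(CC)CC)[C@H]1[C@@H](O[Si](C)(C)C(C)(C)C)/C=C(\C)C[Si](C)(C)C
F5 | step 15 | C8 primary alcohol with allylsilane arm | OCC/C(C)=C1/CC[C@](C)(O[Si](CC)(CC)CC)[C@H]1[C@@H](O[Si](C)(C)C(C)(C)C)/C=C(\C)C[Si](C)(C)C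
F6 | step 15 | C8 aldehyde with allylsilane arm | O=CC/C(C)=C1/CC[C@](C)(O[Si](CC)(CC)CC)[C@H]1[C@@H](O[Si](C)(C)C(C)(C)C)/C=C(\C)C[Si](C)(C)C
F7 | step 19 | 6-O-chloromethanesulfonate of 26 | C/C=C(/C)C(=O)O[C@H]1CC(C)=C2CC[C@](C)(O)[C@H]2[C@@H](OS(=O)(=O)CCl)[C@@H]1C(C)C
F8 | step 6 | trans-6,8-bis(phenylsulfonyl) Diels–Alder adduct | O=S(=O)(c1ccccc1)C1CC(C)=C2CC[C@](C)(O[Si](CC)(CC)CC)[C@H]2C1S(=O)(=O)c1ccccc1
F9 | step 6 | cyclohexa-1,4-diene (C6=C8 and C1=C10) | CC1=C2CC[C@](C)(O[Si](CC)(CC)CC)[C@H]2C=CC1
F10 | step 6 | 6,8-bis-epimer of diol 10 | O[C@@H]1CC(C)=C2CC[C@](C)(O[Si](CC)(CC)CC)[C@H]2[C@@H]1O
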